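(The earlier runs and the new flask are calculated for an exercise, noise included.)

A stirred vessel of constant volume takes its starting material in portions, and the whole charge is counted from the start, so a share can jump when the second portion goes in.

| setting | alpha | zeta | flask |
|---|---|---|---|
| starting material | 0.45 M (in portions, 2) | 0.45 M (in portions, 2) | 0.45 M (in portions, 2) |
| free catalyst | 0.037 mol% | 0.083 mol% | 0.055 mol% |
| impurity | 0.22 mM | 0.22 mM | 0.22 mM |
| remark | run made earlier; portions every 2.5 min | run made earlier; portions every 2.5 min | the portions of starting material follow each other after 2.5 min, the first at the start |
| time |  |  | 5.0 min |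

| run | time / min | starting material / % | isomer of the product B / % | target / % | isomer of the product A / % |
|---|---|---|---|---|---|
| alpha | 0.500 | 39 | 2 | 7 | 2 |
| alpha | 0.833 | 36 | 4 | 13 | 1 |
| alpha | 1.33 | 33 | 1 | 14 | 2 |
| alpha | 2.00 | 33 | 1 | 16 | 3 |
| alpha | 4.00 | 59 | 1 | 26 | 8 |
| alpha | 6.00 | 54 | 5 | 29 | 9 |
| zeta | 1.00 | 35 | 2 | 12 | 0 |
| zeta | 2.00 | 28 | 0 | 15 | 3 |
| zeta | 3.00 | 71 | 5 | 26 | 6 |
| zeta | 4.00 | 58 | 6 | 29 | 7 |
| zeta | 5.00 | 55 | 4 | 28 | 10 |
| zeta | 6.00 | 57 | 3 | 29 | 12 |

(each reading ± 2 percentage points)

- reactions considered so far: starting material <-> target; target <-> isomer of the product A; isomer of the product B <-> starting material; free catalyst + impurity -> spent catalyst; isomer of the product A <-> isomer of the product B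
- percentages count the whole charge, also what has not yet gone in

- where most of what was charged as starting material, at 5.0 min is found (target / starting material / isomer of the product B / isomer of the product A)
- the largest share itself, whichever of these holds it, in percent of the starting material charged

Where do you look first? At the latest readings, zeta at 5.00 min and 6.00 min and alpha at 6.00 min, which give on average 0.286 for the base-ten logarithm of [starting material]/[target], the balance index, which is the inverse of the reaction quotient of starting material <-> target written as a power of ten, and so a ratio, as read, of 1.93.

Does the loading move it? At 6.00 min alpha reads 0.270 and zeta 0.293, although zeta has twice the loading, and that gap lies inside a scatter of 2 percentage points on each reading.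

But the free catalyst charged in the alpha run, 0.167 mM, is less than its impurity, 0.22 mM, so does the second portion stall there? It does not appear to, since target in the alpha run rose from 16% to 29%, and the free catalyst charged to the flask, 0.247 mM, lies between the charges of the two runs.

Has the index recovered by the asked time? In the zeta run it reads 0.436 at 3.00 min, then 0.301 at 4.00 min, and the flask is read as late after its portion as zeta's 5.00 min reading.

My reckoning takes the zeta readings of isomer of the product A and isomer of the product B at that time, 10% and 4%, and splits the remaining 86.0% between starting material and target in the ratio the index stands for, which gives 56.6% starting material as my estimate for the flask. The forecast says starting material at 56%, a little below my figure: “Starting material stays the largest share”.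

The flask gives starting material at 55.6% and target at 28.7%, an index of 0.287, and the forward half-life of starting material by the path to target alone is 1.3 min, short against 5.0 min.

    starting material ⇌ target (K = 0.550, k = 0.00890 /s)
    target ⇌ isomer of the product A (K = 0.660, k = 0.00290 /s)
    isomer of the product B ⇌ starting material (k = 0.00360 /s)
    free catalyst + impurity → spent catalyst (k = 9200 /M/s)
    isomer of the product A ⇌ isomer of the product B (K = 0.420, k = 0.0400 /s)

Left until 12 min, the neighbour flask holds isomer of the product A at 16.9% and isomer of the product B at 7.08%, and the index 0.286, taken as a ratio, splits the remaining 76.0% to give 50.1% starting material, where that flask holds 49.2%.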